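The runs were computed with constants of no real substance, and the scatter is random.

12 min is the time the next flask gets, so the charge of J has to be chosen against that clock.

| setting | Thursday's | Saturday's | epsilon | gamma | delta | theta |
|---|---|---|---|---|---|---|
| Q | 0.018 M | 0.0060 M | 0.012 M | 0.012 M | 0.012 M | 0.012 M |
| E | 0.018 M | 0.0060 M | 0.012 M | 0.012 M | 0.012 M | 0.012 M |
| J | 0.048 M (in portions, 4) | 0.048 M (in portions, 4) | 0.0120 M (in portions, 4) | 0.0300 M (in portions, 4) | 0.0480 M (in portions, 4) | 0.200 M (in portions, 4) |
| remark | run made earlier; portions every 40 s | run made earlier; portions every 40 s | the portions of J follow each other after 40 s, the first at the start | the portions of J follow each other after 40 s, the first at the start | the portions of J follow each other after 40 s, the first at the start | the portions of J follow each other after 40 s, the first at the start |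
| time |  |  | 12 min | 12 min | 12 min | 12 min |

| run | time / min | D / % | Q / % |
|---|---|---|---|
| Thursday's | 0.833 | 3.1 | 45.4 |
| Thursday's | 2.50 | 16.6 | 37.7 |
| Thursday's | 5.00 | 32.9 | 27.4 |
| Thursday's | 8.00 | 46.4 | 20.4 |
| Saturday's | 0.500 | 2.8 | 47.6 |
| Saturday's | 1.33 | 5.5 | 44.7 |
| Saturday's | 3.00 | 21.9 | 32.2 |
| Saturday's | 8.00 | 49.8 | 15.4 |

(each reading ± 1 percentage point)

- J is single-handed; Q and E are mirror images of each other, charged as a racemate, each of them at the stated concentration
- the numbers in the tables scatter by 1 percentage point (one standard deviation)
- steps that have been proposed: J + E -> Z; E <-> G; Q <-> G; J + Q -> D; D <-> Z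
- the handed part of J does not stay in what it makes, so the products of the two hands are mirror images too

- all flasks from highest to lowest amount of D, in percent of the Q and E together charged, at 12 min (epsilon / gamma / delta / theta)
- the amount of D, in percent of the Q and E together charged of the flask you put first, at 12 min
- the amount of D, in percent of the Q and E together charged of the flask you put last, at 12 min

Saturday's run gives the measure. From 3.00 min to 8.00 min its D rises by 28 percentage points, while mean Q stands at 23.8% and c_J, less the J spent on D, at 0.0437 M. The rate constant of J + Q → D therefore reads k = 5.37 M⁻¹ min⁻¹. The product k·c_J is the pull of J on Q, a pseudo-first-order rate, and its inverse is a time constant. Saturday's D plus Q reaches 65.2%, more than the Q charged, so E feeds Q through G.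

The crossing lies where the time constant equals the clock, at c_J = 0.0155 M. Epsilon's whole charge stands below it, with a time constant of 15.5 min. The whole charge and the starting Q, held over the clock, reckon to 38.6% of D for epsilon. That is an estimate from above, for J comes in portions and Q fell to 15.4% in Saturday's run. Theta's whole charge stands far above it, with a time constant of 0.932 min, at a cost of 8.33 times the Q and E together. The reckoning commits to D rising with the charge of J across these four flasks, and so to charging theta.

The forecast gives theta > delta > gamma > epsilon, with 75% (66% to 84%) and 22% (18.5% to 25.5%), reading the runs as “a dynamic kinetic resolution”.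

The flasks give theta > delta > gamma > epsilon, with theta at 75.5% of D and epsilon at 22.0%.

    J + E → Z (k = 0.993 M⁻¹ min⁻¹)
    E ⇌ G (K = 0.0424, k = 0.983 min⁻¹)
    Q ⇌ G (K = 0.0424, k = 0.983 min⁻¹)
    J + Q → D (k = 5.93 M⁻¹ min⁻¹)
    D ⇌ Z (k = 0.00364 min⁻¹)

D and Z relax into each other with a half-life of 95.2 min, longer than the 12 min of the run. From 6.00 min to 12.0 min, k with epsilon's mean c_J and mean Q gives 8.6 points of D, against 9 points gained. Over the same stretch in delta it gives 19 points, against 19 points gained.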